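# Proposed total synthesis of CNP0596241.1 (12-O-acetyl-6,7-dehydroroyleanone 19,20-olide)

## Analysis of the target

- **Skeleton.** The target (27) is an abietane in which ring C (C8, C9, C11–C14) is a fully substituted 1,4-benzoquinone carrying an enol acetate at C12 and isopropyl at C13. Ring B holds a C6=C7 double bond conjugated to that quinone, and ring A is a plain cyclohexane.
- **The bridge.** A δ-lactone C19(=O)–O–C20H2 spans C4 and C10 across C5, so ring A and the lactone together form a 3-oxabicyclo[3.3.1]nonan-2-one.
- **Stereocentres.** There are three contiguous centres: C4 (quaternary: C18 methyl, C19 carbonyl), C5 (H) and C10 (quaternary: C20, C9), in the (4S,5R,10R) configuration, i.e. C19 and C20 both β and diaxial, H-5 α, A/B trans.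
- **How they relate.** C4 and C10 are the bridgeheads of the bicycle, so their relative configuration is dictated by the bridge. Once the bridge exists, only two variables remain: the orientation of C5 relative to the lactone and the absolute sense.
- **Sensitive groups.** The enol acetate on the quinone is cleaved by mild base or nucleophiles, the quinone is reduced and attacked by organometallics, the lactone does not tolerate unselective strong nucleophiles, and H-5 is vinylogously acidic through C6=C7–C8=C9–C11=O.
- **What makes it hard.** Two quaternary centres in a 1,3-relationship each carry an oxidised one-carbon substituent; C20 oxidation removes the usual angular-methyl logic of terpene synthesis; and the unsymmetrical quinone must carry O at C12 and isopropyl at C13, not the reverse.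

## Retrosynthetic reasoning

**Acetate and O-alkyl group.** The enol acetate of 27 is put on last from hydroxyquinone 26, which comes from the isopropyl ether 25. The C12 oxygen is thus carried as a robust vinylogous ester through the ring C construction and unmasked only at the end.

**Ring C (bonds C9–C11 and C8–C14).** The quinone of 25 is cut into a four-carbon squarate piece and the C8=C9 alkene of ring B. The precursor is the 4-dienyl-4-silyloxycyclobutenone 22, assembled from vinyl iodide 15, diisopropyl squarate 16 and isopropylmagnesium chloride 20. This cut was chosen because 16 already holds C11–C14 at the right oxidation level, and the order of the two additions places isopropyl next to C14 and the ether oxygen next to C11. The forward step is a thermal 4π opening/6π closure of 22 followed by oxidation.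

**Ring B handle.** Iododiene 15 is traced to enone 12. The C7 carbonyl serves twice: it activates C8 for α-iodination (13), and after reduction (14) it leaves as the C6=C7 double bond. No oxygen has to be removed from C7 later.

**Ring A (bond C3–C4).** Tricycle 12 is opened at C3–C4 to the α-methylene lactone 10, which carries a 3-chloropropyl arm on C10. Conjugate hydride addition turns the exocyclic methylene into the C18 methyl and gives lactone enolate 11 regiospecifically. The arm on C10 can reach only one face of that enolate, so C4 needs no separate control.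

**Key disconnection (bond C4–C5, lactone ring, C5 and C10 together).** Bicycle 10 is cut at C4–C5 to the achiral dienone 8, whose two enone arms (C5=C6 and C9=C8) are enantiotopic. The acrylate on C20–O is the latent C19/C4/C18 unit. The forward reaction is a catalytic enantioselective intramolecular Rauhut–Currier reaction: it must pick one enone arm, which sets C10 and C5 at once, and close the δ-lactone.

**Dearomatisation.** Dienone 8 comes from acrylate 7 by oxidation of the doubly allylic CH2. Ester 7 comes from alcohol 5 and acryloyl chloride 6, and 5 from acid 4. Acid 4 is the Birch reductive alkylation product of benzoic acid 1 with 1-bromo-3-chloropropane 2. The benzene ring of 1 becomes ring B, its ipso carbon becomes C10, and its carboxyl carbon becomes C20.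

## Alternatives that were turned down

**Alternative 1:** Polyene bicyclisation (the textbook route). Cut C4–C5 and C9–C10. An aryl-terminated β-keto ester A1 would be cyclised with Mn(OAc)3/Cu(OAc)2 (or a Lewis acid) to tricycle A2. Turned down for these reasons:
- C20 must ride on the central alkene as an allylic CH2OR group, which slows the second ring closure and can ionise.
- The C3 ketone needed to generate the C4 radical must be removed afterwards.
- Absolute control is only available through a stoichiometric chiral ester.
- The ring closure must occur at C9, ortho to the C11 methoxy group, on an arene that Mn(OAc)3 itself oxidises.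
- The arene costs about three steps to make, and several more are needed to reach the quinone and the C6=C7 bond. The lactone is still not closed in A2.

**Alternative 2:** Type 2 intramolecular Diels–Alder reaction. Cut C4–C5 and C2–C3. The methacrylate triene A3 would cyclise to the bridged lactone A4 with a bridgehead C1=C10 alkene; protonation and Friedel–Crafts closure at the bridgehead cation would then give ring B. It is attractive because the bridge and the C5 orientation (from the diene geometry) arise in one step. Turned down for these reasons:
- A three-atom ester tether must reach its disfavoured s-cis conformation and deliver an anti-Bredt bicyclo[3.3.1]non-1-ene. Closures of that tether length need temperatures at which A3 would polymerise or fragment.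
- A3 is achiral and offers no two-point binding for a chiral Lewis acid, so there is no defensible source of absolute configuration.
- The following cation sits next to the electron-withdrawing C20–O bond. The risk would lie in two consecutive steps.

**Alternative 3:** Relay from the chiral pool. (+)-Podocarpic acid A5 already has C4, C5 and C10. A carboxyl-directed C20–H lactonisation would give A6, followed by isopropylation and ring C oxidation. Turned down for these reasons:
- All three stereocentres are bought, and the key step makes a single C–O bond.
- Hydrogen transfer from C20 to an oxygen- or nitrogen-centred radical on C19 needs a seven-membered transition state. It competes with decarboxylation of the tertiary acyloxy radical and with abstraction at benzylic C7.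
- A6 still lacks the isopropyl group, two ring C oxygens and the C6=C7 bond, which means a long oxidation sequence on an electron-rich arene.

Key step: step 5

**Remarks before the steps.**
- Abietane numbering is used for all intermediates: ring A is C1–C5 and C10; ring B is C5–C10; ring C is C8, C9 and C11–C14; C18 is the methyl on C4; C19 is the lactone carbonyl; C20 is the lactone CH2.
- Compounds 1, 2, 6, 16 and 20 are commercial.
- Assumption: the (S)-aminophosphine is taken to deliver the enantiomer drawn for 10. If the sense of induction in this six-membered-lactone series proves opposite, the (R)-catalyst from D-valine is used instead.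

## Steps

Step 1
Reactants: 1 benzoic acid; 2 1-bromo-3-chloropropane
Product: 4 1-(3-chloropropyl)cyclohexa-2,5-diene-1-carboxylic acid, via dilithium dienolate 3 (not isolated)
Conditions: Li, NH3(l)/THF, −78 °C; then 2, −78 °C → −33 °C; NH4Cl, then aq. HCl
Reagents that add atoms: 1-bromo-3-chloropropane (compound 2), ClCCCBr
Why: Birch reductive alkylation; the dianion 3 is alkylated at the ipso carbon by the more reactive bromide end, creating the future C10 with its C1–C3 arm and leaving the C3 chloride untouched. No stereocentre is formed, since 4 has a mirror plane.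

Step 2
Reactants: 4 1-(3-chloropropyl)cyclohexa-2,5-diene-1-carboxylic acid
Product: 5 [1-(3-chloropropyl)cyclohexa-2,5-dien-1-yl]methanol
Conditions: LiAlH4, Et2O, 0 → 23 °C
Reagents that add atoms: none
Why: Hydride reduction of the acid to the neopentyl alcohol (the future C20–OH); the skipped diene and the primary chloride should be inert at this temperature.

Step 3
Reactants: 5 [1-(3-chloropropyl)cyclohexa-2,5-dien-1-yl]methanol; 6 acryloyl chloride
Product: 7 [1-(3-chloropropyl)cyclohexa-2,5-dien-1-yl]methyl prop-2-enoate
Conditions: Et3N, CH2Cl2, −20 → 0 °C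
Reagents that add atoms: acryloyl chloride (compound 6), C=CC(Cl)=O
Why: O-Acylation; the acrylate brings C19, C4 and C18 and becomes the tether for the key step.

Step 4
Reactants: 7 [1-(3-chloropropyl)cyclohexa-2,5-dien-1-yl]methyl prop-2-enoate
Product: 8 [1-(3-chloropropyl)-4-oxocyclohexa-2,5-dien-1-yl]methyl prop-2-enoate
Conditions: Rh2(cap)4 (dirhodium tetrakis(caprolactamate), 1 mol%), t-BuOOH (70% aq.), K2CO3, CH2Cl2, 23 °C
Reagents that add atoms: tert-butyl hydroperoxide, CC(C)(C)OO
Why: Oxidation of the doubly allylic CH2 of a Birch-derived 1,4-diene to the cross-conjugated dienone, a known conversion for 1-substituted cyclohexa-2,5-dienes; the quaternary C10 blocks aromatisation and the electron-poor acrylate should be spared. The carbonyl becomes C7.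

Step 5
Reactants: 8 [1-(3-chloropropyl)-4-oxocyclohexa-2,5-dien-1-yl]methyl prop-2-enoate
Product: 10 cis-fused bicyclic α-methylene-δ-lactone enone (10β-CH2O, 5α-H; 3-chloropropyl on C10; C4=CH2; C7=O; C8=C9), via phosphonium enolate 9 (not isolated)
Conditions: (S)-Ph2PCH2CH(i-Pr)NHTs (20 mol%), toluene, 0 → 23 °C
Reagents that add atoms: none
Why: Enantioselective intramolecular Rauhut–Currier reaction: the phosphine adds to the acrylate β-carbon to give 9, whose α-carbon (C4) adds to one of the two enantiotopic dienone β-carbons (C5); proton shift and loss of the phosphine then give the exocyclic methylene and return the catalyst. The closest known reaction is the desymmetrisation of acrylate-tethered cyclohexa-2,5-dienones to α-methylene-γ-butyrolactones with amino-acid-derived phosphine–sulfonamide catalysts; here the tether is one CH2 longer. The δ-lactone closes by a 6-exo-trig Michael addition. The three-atom tether lets C4 reach C5 only on the face that carries C20, so the lactone is cis-fused and H-5 ends up anti to C20, which is the trans A/B relationship of the target. C10 becomes stereogenic in the same event, because the two arms are differentiated. The absolute sense is set by the catalyst, whose sulfonamide N–H should hydrogen-bond to the dienone carbonyl and thereby direct the enolate to one arm. The step needs chemoselective phosphine addition to the acrylate; this is secured because the dienone β-carbons are neopentyl, the primary chloride alkylates phosphines only slowly, and 8 has no enolisable hydrogen.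

Step 6
Reactants: 10 cis-fused bicyclic α-methylene-δ-lactone enone
Product: 12 tricyclic enone lactone (rings A and B plus the 19,20-lactone; 4α-CH3, 5α-H, C7=O, C8=C9), via potassium lactone enolate 11 (not isolated)
Conditions: K[(s-Bu)3BH] (1.0 equiv), THF, −78 °C; then DMPU, −78 → 40 °C
Reagents that add atoms: none
Why: Conjugate reduction–intramolecular alkylation: hydride adds to the unhindered exocyclic CH2 (which becomes C18), and enolate 11 closes ring A by a 6-(enolexo)-exo-tet displacement of the C3 chloride. The arm on C10 can reach C4 only from one face of the lactone ring, so the C4 configuration (C19 β, C18 α) is forced by the bicyclo[3.3.1] geometry. The ring B enone is a slower acceptor because C9 is neopentyl.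

Step 7
Reactants: 12 tricyclic enone lactone
Product: 13 8-iodo enone lactone
Conditions: I2, pyridine/CH2Cl2 (1:1), 23 °C
Reagents that add atoms: iodine, II
Why: α-Iodination of a cyclohexenone by pyridine conjugate addition, iodination of the enolate and elimination; it places the metalation handle on C8 without touching the lactone.

Step 8
Reactants: 13 8-iodo enone lactone
Product: 14 8-iodo-7-hydroxy allylic alcohol (either C7 epimer; the centre is removed in step 9)
Conditions: NaBH4, CeCl3·7H2O, MeOH, −40 → 0 °C
Reagents that add atoms: none
Why: Luche 1,2-reduction of the iodoenone; the hindered lactone and the vinyl iodide are stable to borohydride.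

Step 9
Reactants: 14 8-iodo-7-hydroxy allylic alcohol
Product: 15 8-iodo-6,8-diene lactone
Conditions: Ph2S[OC(CF3)2Ph]2 (Martin sulfurane), CH2Cl2, 0 → 23 °C
Reagents that add atoms: none
Why: Sulfurane dehydration of a secondary allylic alcohol; the only β-hydrogens are on C6, so elimination can only give the conjugated C6=C7–C8=C9 diene, and the quaternary C10 blocks aromatisation.

Step 10
Reactants: 15 8-iodo-6,8-diene lactone; 16 diisopropyl squarate
Product: 19 4-dienyl-2,3-diisopropoxy-4-(trimethylsilyloxy)cyclobut-2-en-1-one (dienyl = C8 of the lactone diene; carbinol epimers), via dienyllithium 17 (not isolated), via lithium alkoxide 18 (not isolated)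
Conditions: t-BuLi (2.1 equiv), THF/Et2O, −100 °C; cannulate into 16, THF, −78 °C; then Me3SiCl, −78 → 0 °C
Reagents that add atoms: diisopropyl squarate (compound 16), CC(C)OC1=C(OC(C)C)C(=O)C1=O; chlorotrimethylsilane, C[Si](C)(C)Cl
Why: Iodine–lithium exchange is much faster at −100 °C than addition to the hindered lactone (quaternary α-carbon), and the dienyllithium adds 1,2 to one squarate carbonyl; silylation protects the carbinol so that the second nucleophile can be added cleanly.

Step 11
Reactants: 19 4-dienyl-2,3-diisopropoxy-4-(trimethylsilyloxy)cyclobut-2-en-1-one; 20 isopropylmagnesium chloride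
Product: 22 4-dienyl-2-isopropoxy-3-isopropyl-4-(trimethylsilyloxy)cyclobut-2-en-1-one, via tertiary alkoxide adduct 21 (not isolated)
Conditions: 20, CeCl3, THF, −78 °C; then (CF3CO)2O, −78 → 0 °C; aq. NaHCO3
Reagents that add atoms: isopropylmagnesium chloride (compound 20), CC(C)[Mg]Cl; water, O
Why: The organocerium reagent adds to the strained cyclobutenone carbonyl in preference to the hindered lactone. Trifluoroacetylation and ionisation of the new tertiary carbinol, followed by hydrolysis of the resulting vinylogous oxocarbenium ion, transpose the carbonyl (the known regio-complementary squarate sequence). The isopropyl carbon thereby ends up next to the dienyl carbinol carbon, which is what puts isopropyl on C13 and oxygen on C12.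

Step 12
Reactants: 22 4-dienyl-2-isopropoxy-3-isopropyl-4-(trimethylsilyloxy)cyclobut-2-en-1-one
Product: 25 12-O-isopropyl-6,7-dehydroroyleanone 19,20-olide (the 12-isopropoxy quinone), via dienylketene 23 (not isolated), via hydroquinone mono(trimethylsilyl) ether 24 (not isolated)
Conditions: toluene, 110 °C; then (NH4)2Ce(NO3)6, MeCN/H2O, 0 °C
Reagents that add atoms: none
Why: Moore rearrangement: conrotatory 4π opening with the silyloxy group turning outward gives ketene 23, 6π closure onto C9 and tautomerisation give 24, and tetravalent cerium oxidises 24 to the quinone with loss of the silyl group. The ketene carbon becomes C11 and the carbinol carbon becomes C14, and the C6=C7 bond is already in place.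

Step 13
Reactants: 25 12-O-isopropyl-6,7-dehydroroyleanone 19,20-olide
Product: 26 6,7-dehydroroyleanone 19,20-olide (12-hydroxy quinone)
Conditions: BCl3, CH2Cl2, −78 → 0 °C; then H2O
Reagents that add atoms: none
Why: Chelation-assisted cleavage of the isopropyl vinylogous ester by coordination of boron to the C11 carbonyl; the secondary alkyl group leaves as 2-chloropropane while the lactone and the diene-quinone are left intact at low temperature.

Step 14
Reactants: 26 6,7-dehydroroyleanone 19,20-olide
Product: 27 target, 12-O-acetyl-6,7-dehydroroyleanone 19,20-olide (4S,5R,10R)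
Conditions: Ac2O, pyridine, CH2Cl2, 0 °C
Reagents that add atoms: acetic anhydride, CC(=O)OC(C)=O
Why: O-Acetylation of the acidic hydroxyquinone under mild conditions, kept short and cold so that the vinylogously acidic H-5 is not disturbed.

## Compound list

1 | benzoic acid | OC(=O)c1ccccc1 | starting material
2 | 1-bromo-3-chloropropane | ClCCCBr | starting material
3 | dilithium dienolate of 1,4-dihydrobenzoic acid | [Li+].[Li+].[O-]C([O-])=C1C=CCC=C1 | intermediate
4 | 1-(3-chloropropyl)cyclohexa-2,5-diene-1-carboxylic acid | OC(=O)C1(CCCCl)C=CCC=C1 | intermediate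
5 | [1-(3-chloropropyl)cyclohexa-2,5-dien-1-yl]methanol | OCC1(CCCCl)C=CCC=C1 | intermediate
6 | acryloyl chloride | C=CC(Cl)=O | starting material
7 | [1-(3-chloropropyl)cyclohexa-2,5-dien-1-yl]methyl prop-2-enoate | C=CC(=O)OCC1(CCCCl)C=CCC=C1 | intermediate
8 | [1-(3-chloropropyl)-4-oxocyclohexa-2,5-dien-1-yl]methyl prop-2-enoate | C=CC(=O)OCC1(CCCCl)C=CC(=O)C=C1 | intermediate
9 | phosphonium enolate from the catalyst and the acrylate of 8 | [O-]C(OCC1(CCCCl)C=CC(=O)C=C1)=CC[P+](c1ccccc1)(c1ccccc1)C[C@H](C(C)C)NS(=O)(=O)c1ccc(C)cc1 | intermediate
10 | cis-fused bicyclic α-methylene-δ-lactone enone (10β-CH2O, 5α-H, 3-chloropropyl on C10) | O=C1C=C[C@]2(CCCCl)COC(=O)C(=C)[C@@H]2C1 | intermediate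
11 | potassium lactone enolate of the C18-methyl lactone | O=C1C=C[C@]2(CCCCl)COC([O-])=C(C)[C@@H]2C1.[K+] | intermediate
12 | tricyclic enone lactone (4α-CH3, 5α-H, 19,20-olide, 7-oxo, Δ8) | O=C1C=C[C@]23CCC[C@](C)(C(=O)OC2)[C@@H]3C1 | intermediate
13 | 8-iodo enone lactone | O=C1C(I)=C[C@]23CCC[C@](C)(C(=O)OC2)[C@@H]3C1 | intermediate
14 | 8-iodo-7-hydroxy allylic alcohol (C7 epimers) | OC1C(I)=C[C@]23CCC[C@](C)(C(=O)OC2)[C@@H]3C1 | intermediate
15 | 8-iodo-6,8-diene lactone | IC1=C[C@]23CCC[C@](C)(C(=O)OC2)[C@@H]3C=C1 | intermediate
16 | diisopropyl squarate | CC(C)OC1=C(OC(C)C)C(=O)C1=O | starting material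
17 | C8 dienyllithium | [Li]C1=C[C@]23CCC[C@](C)(C(=O)OC2)[C@@H]3C=C1 | intermediate
18 | lithium alkoxide of the squarate 1,2-adduct | [Li+].[O-]C1(C(=O)C(OC(C)C)=C1OC(C)C)C1=C[C@]23CCC[C@](C)(C(=O)OC2)[C@@H]3C=C1 | intermediate
19 | 4-dienyl-2,3-diisopropoxy-4-(trimethylsilyloxy)cyclobut-2-en-1-one | C[Si](C)(C)OC1(C(=O)C(OC(C)C)=C1OC(C)C)C1=C[C@]23CCC[C@](C)(C(=O)OC2)[C@@H]3C=C1 | intermediate
20 | isopropylmagnesium chloride | CC(C)[Mg]Cl | starting material
21 | tertiary alkoxide adduct of isopropyl addition (drawn as the alcohol) | C[Si](C)(C)OC1(C(O)(C(C)C)C(OC(C)C)=C1OC(C)C)C1=C[C@]23CCC[C@](C)(C(=O)OC2)[C@@H]3C=C1 | intermediate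
22 | 4-dienyl-2-isopropoxy-3-isopropyl-4-(trimethylsilyloxy)cyclobut-2-en-1-one | CC(C)OC1=C(C(C)C)C(O[Si](C)(C)C)(C1=O)C1=C[C@]23CCC[C@](C)(C(=O)OC2)[C@@H]3C=C1 | intermediate
23 | dienylketene | O=C=C(OC(C)C)/C(C(C)C)=C(\C1=C[C@]23CCC[C@](C)(C(=O)OC2)[C@@H]3C=C1)O[Si](C)(C)C | intermediate
24 | hydroquinone mono(trimethylsilyl) ether (11-OH, 14-OSiMe3, 12-O-isopropyl) | CC(C)Oc1c(C(C)C)c(O[Si](C)(C)C)c2c(c1O)[C@]13CCC[C@](C)(C(=O)OC1)[C@@H]3C=C2 | intermediate
25 | 12-O-isopropyl-6,7-dehydroroyleanone 19,20-olide | CC(C)OC1=C(C(C)C)C(=O)C2=C(C1=O)[C@]13CCC[C@](C)(C(=O)OC1)[C@@H]3C=C2 | intermediate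
26 | 6,7-dehydroroyleanone 19,20-olide | OC1=C(C(C)C)C(=O)C2=C(C1=O)[C@]13CCC[C@](C)(C(=O)OC1)[C@@H]3C=C2 | intermediate
27 | 12-O-acetyl-6,7-dehydroroyleanone 19,20-olide (4S,5R,10R) | CC(=O)OC1=C(C(C)C)C(=O)C2=C(C1=O)[C@]13CCC[C@](C)(C(=O)OC1)[C@@H]3C=C2 | target

## Step count and risk

Total step count: 14. Longest linear sequence: 14 steps from benzoic acid 1. All other inputs (2, 6, 16, 20) are commercial and enter directly.

**Step 5 (key step).** The δ-lactone closure is entropically less favourable than the five-membered closure that this catalyst class is known for. Cyclisation may therefore be slow, so that reversible phosphine addition to the dienone or slow alkylation of the catalyst by the chloride competes, or the hydrogen-bonded transition state may discriminate the two enone arms poorly. Fallback, setting out from 5: esterification with diethylphosphonoacetic acid gives [1-(3-chloropropyl)cyclohexa-2,5-dien-1-yl]methyl 2-(diethoxyphosphoryl)acetate F1, and the oxidation of step 4 gives its dienone F2. F2 has an acidic C–H, so it can undergo the desymmetrising intramolecular Michael addition under a cinchona-derived bifunctional thiourea or a phase-transfer salt (cinchoninium or cinchonidinium, whichever leads to the enantiomeric series drawn), to give the cis-fused α-phosphono lactone F3. A Horner–Wadsworth–Emmons reaction of F3 with aqueous formaldehyde and K2CO3 installs the exocyclic methylene and returns to the route at 10.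

**Step 6.** Hydride may be delivered to the ring B enone (conjugate or carbonyl reduction) in competition with the methylene lactone. The alkylation by a primary chloride may also be slow enough for proton transfer from C6 to quench the lactone enolate. Fallback, setting out from 10: Luche reduction removes the competing acceptor and gives the allylic alcohol F4 (7-hydroxy, methylene lactone intact). Treatment of F4 with two equivalents of K[(s-Bu)3BH] and DMPU then effects the reductive ring A closure on the alkoxide to give the tricyclic allylic alcohol F5, and MnO2 oxidation of F5 returns to the route at 12.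

**Step 11.** The isopropyl nucleophile may attack the lactone carbonyl, or reduce rather than add to the cyclobutenone, and the silyl ether may be lost during the anhydride-induced transposition. Fallback, which carries the isopropyl group in the electrophile so that the lactone never meets an alkyl organometallic, setting out from 16 and 15: isopropyllithium adds to 16 to give 4-hydroxy-2,3-diisopropoxy-4-isopropylcyclobut-2-en-1-one F6. Trifluoroacetic anhydride followed by isopropanol converts F6 into the monoketal 2,4,4-triisopropoxy-3-isopropylcyclobut-2-en-1-one F7. Dienyllithium 17 (from 15 as in step 10) adds to the only carbonyl of F7, and the alkoxide is capped with t-BuMe2SiOTf to give the silyl ether ketal F8. Mild hydrolysis of the ketal (oxalic acid on wet silica) gives the 4-dienyl-2-isopropoxy-3-isopropyl-4-(tert-butyldimethylsilyloxy)cyclobutenone F9. Thermolysis and cerium oxidation as in step 12 return to the route at 25.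

**Step 4.** Peroxyl radicals may add to or polymerise the acrylate, or the oxidation may stall at the allylic peroxide stage. Fallback with a masked acrylate, setting out from 5: acylation with 3-chloropropanoyl chloride gives [1-(3-chloropropyl)cyclohexa-2,5-dien-1-yl]methyl 3-chloropropanoate F10. The same oxidation gives the dienone F11, and dehydrochlorination of F11 with Et3N unveils the acrylate and returns to the route at 8.

**Step 9.** The allylic C7 centre may ionise, which would lead to allylic substitution or a 1,2-shift from the neighbouring quaternary C10 instead of clean elimination. Fallback, which postpones the elimination to the quinone stage where loss of the C7 oxygen gives the fully conjugated system, setting out from 14: silylation gives the 7-(tert-butyldimethylsilyloxy)-8-iodo alkene F12. Steps 10 and 11 applied to F12 give first the squarate adduct F13 and then the transposed cyclobutenone F14. Step 12 gives the 7-silyloxy-12-isopropoxy quinone F15. Treatment of F15 with TsOH in warm benzene eliminates the silanol and returns to the route at 25.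

## Further compounds

F1 | step 5 | [1-(3-chloropropyl)cyclohexa-2,5-dien-1-yl]methyl 2-(diethoxyphosphoryl)acetate | CCOP(=O)(OCC)CC(=O)OCC1(CCCCl)C=CCC=C1
F2 | step 5 | [1-(3-chloropropyl)-4-oxocyclohexa-2,5-dien-1-yl]methyl 2-(diethoxyphosphoryl)acetate | CCOP(=O)(OCC)CC(=O)OCC1(CCCCl)C=CC(=O)C=C1
F3 | step 5 | cis-fused α-(diethoxyphosphoryl)-δ-lactone enone (10β-CH2O, 5α-H; phosphonate carbon epimers) | O=C1C=C[C@]2(CCCCl)COC(=O)C(P(=O)(OCC)OCC)[C@@H]2C1
F4 | step 6 | 7-hydroxy bicyclic α-methylene-δ-lactone (C7 epimers) | OC1C=C[C@]2(CCCCl)COC(=O)C(=C)[C@@H]2C1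
F5 | step 6 | tricyclic 7-hydroxy-Δ8 lactone (C7 epimers) | OC1C=C[C@]23CCC[C@](C)(C(=O)OC2)[C@@H]3C1
F6 | step 11 | 4-hydroxy-2,3-diisopropoxy-4-isopropylcyclobut-2-en-1-one | CC(C)OC1=C(OC(C)C)C(O)(C(C)C)C1=O
F7 | step 11 | 2,4,4-triisopropoxy-3-isopropylcyclobut-2-en-1-one | CC(C)OC1=C(C(C)C)C(=O)C1(OC(C)C)OC(C)C
F8 | step 11 | 1-dienyl-1-(tert-butyldimethylsilyloxy)-3,4,4-triisopropoxy-2-isopropylcyclobut-2-ene | CC(C)OC1=C(C(C)C)C(O[Si](C)(C)C(C)(C)C)(C2=C[C@]34CCC[C@](C)(C(=O)OC3)[C@@H]4C=C2)C1(OC(C)C)OC(C)C
F9 | step 11 | 4-dienyl-2-isopropoxy-3-isopropyl-4-(tert-butyldimethylsilyloxy)cyclobut-2-en-1-one | CC(C)OC1=C(C(C)C)C(O[Si](C)(C)C(C)(C)C)(C1=O)C1=C[C@]23CCC[C@](C)(C(=O)OC2)[C@@H]3C=C1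
F10 | step 4 | [1-(3-chloropropyl)cyclohexa-2,5-dien-1-yl]methyl 3-chloropropanoate | ClCCC(=O)OCC1(CCCCl)C=CCC=C1
F11 | step 4 | [1-(3-chloropropyl)-4-oxocyclohexa-2,5-dien-1-yl]methyl 3-chloropropanoate | ClCCC(=O)OCC1(CCCCl)C=CC(=O)C=C1
F12 | step 9 | 7-(tert-butyldimethylsilyloxy)-8-iodo-Δ8 lactone | CC(C)(C)[Si](C)(C)OC1C(I)=C[C@]23CCC[C@](C)(C(=O)OC2)[C@@H]3C1
F13 | step 9 | squarate adduct of the 7-silyloxy alkenyllithium (4-OSiMe3, 2,3-diisopropoxy) | CC(C)OC1=C(OC(C)C)C(O[Si](C)(C)C)(C1=O)C1=C[C@]23CCC[C@](C)(C(=O)OC2)[C@@H]3CC1O[Si](C)(C)C(C)(C)C
F14 | step 9 | transposed 2-isopropoxy-3-isopropyl cyclobutenone of the 7-silyloxy series | CC(C)OC1=C(C(C)C)C(O[Si](C)(C)C)(C1=O)C1=C[C@]23CCC[C@](C)(C(=O)OC2)[C@@H]3CC1O[Si](C)(C)C(C)(C)C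
F15 | step 9 | 7-(tert-butyldimethylsilyloxy)-12-O-isopropylroyleanone 19,20-olide | CC(C)OC1=C(C(C)C)C(=O)C2=C(C1=O)[C@]13CCC[C@](C)(C(=O)OC1)[C@@H]3CC2O[Si](C)(C)C(C)(C)C
A1 | alternative 1 | ethyl (6Z)-6-[(benzyloxy)methyl]-2-methyl-3-oxo-9-(2,4,5-trimethoxy-3-isopropylphenyl)non-6-enoate | CCOC(=O)C(C)C(=O)CC/C(COCc1ccccc1)=C/CCc1cc(OC)c(OC)c(C(C)C)c1OC
A2 | alternative 1 | ethyl 20-benzyloxy-11,12,14-trimethoxy-3-oxoabieta-8,11,13-trien-19-oate | CCOC(=O)[C@@]1(C)C(=O)CC[C@]2(COCc3ccccc3)c3c(OC)c(OC)c(C(C)C)c(OC)c3CC[C@@H]12
A3 | alternative 2 | (2Z)-2-ethenyl-5-(2,4,5-trimethoxy-3-isopropylphenyl)pent-2-en-1-yl 2-methylprop-2-enoate | CC(=C)C(=O)OC/C(C=C)=C\CCc1cc(OC)c(OC)c(C(C)C)c1OC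
A4 | alternative 2 | bridged lactone with bridgehead C1=C10 alkene (3-oxabicyclo[3.3.1]non-5-en-2-one core; one enantiomer of the racemate drawn) | C[C@@]12CCC=C(COC1=O)[C@H]2CCc1cc(OC)c(OC)c(C(C)C)c1OC
A5 | alternative 3 | (+)-podocarpic acid | O=C(O)[C@@]1(C)CCC[C@]2(C)c3cc(O)ccc3CC[C@@H]12
A6 | alternative 3 | 12-methoxypodocarpa-8,11,13-trien-19,20-olide | COc1ccc2c(c1)[C@]13CCC[C@](C)(C(=O)OC1)[C@@H]3CC2
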